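**Retrosynthetic overview**
1. The furan ring is formed last: the O1–C2 bond comes from cyclodehydration of an o‑hydroxy‑deoxybenzoin, released by global MOM cleavage in the same flask (no alkyne, no Sonogashira).
2. The C3–C3a bond comes from Pd‑catalysed α‑arylation of a di‑ortho‑prenylated aryl methyl ketone with a prenylated resorcinol bromide; the acetyl carbons become C2 and C3.
3. Ketone fragment: 3,5‑dihydroxyacetophenone → bis‑MOM ether → 2,6‑dibromide → double Stille prenylation.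
4. Bromide fragment: resorcinol → bis‑MOM ether → two directed ortho‑metalations (C2 prenylation, then C4 bromination).
5. Ring order: both benzene rings are bought; the furan is the only ring built (step 8).

Assumption: the target has no stereocentre and no stereogenic axis (the resorcinol ring is symmetric about the aryl–furan bond), so it is achiral and "single enantiomer" needs no stereocontrol. Abbreviations: MOM = methoxymethyl, prenyl = 3‑methylbut‑2‑en‑1‑yl.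

**Step 1**
Reactants: 1 3,5‑dihydroxyacetophenone
Product: 2 1‑[3,5‑bis(methoxymethoxy)phenyl]ethan‑1‑one
Conditions: MOMCl (2.5 equiv), i‑Pr2NEt (3 equiv), CH2Cl2, 0 °C → rt
Reagents that add atoms: chloromethyl methyl ether (MOMCl), COCCl
Why: Base‑mediated O‑alkylation (MOM protection) of both phenols gives acetal ethers that survive NBS, Pd catalysis and strong base and come off together at the end.

**Step 2**
Reactants: 2 1‑[3,5‑bis(methoxymethoxy)phenyl]ethan‑1‑one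
Product: 3 1‑[2,6‑dibromo‑3,5‑bis(methoxymethoxy)phenyl]ethan‑1‑one
Conditions: NBS (2.1 equiv), MeCN, 0 °C → rt, dark
Reagents that add atoms: N‑bromosuccinimide, O=C1CCC(=O)N1Br
Why: Electrophilic aromatic bromination puts each bromine para to one OMOM and ortho to the other (C2, C6), as in known 3,5‑dialkoxyaryl carbonyl compounds, while C4 between the two OMOM groups is the slowest site and the ketone α‑position is untouched without acid.

**Step 3**
Reactants: 3 1‑[2,6‑dibromo‑3,5‑bis(methoxymethoxy)phenyl]ethan‑1‑one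
Product: 4 1‑[3,5‑bis(methoxymethoxy)‑2,6‑bis(3‑methylbut‑2‑en‑1‑yl)phenyl]ethan‑1‑one
Conditions: tributyl(prenyl)stannane (3 equiv), Pd(PPh3)4 (10 mol %), DMF, 100 °C
Reagents that add atoms: tributyl(3‑methylbut‑2‑en‑1‑yl)stannane, CCCC[Sn](CCCC)(CCCC)CC=C(C)C
Why: Double Stille cross‑coupling, in which the hindered aryl(η3‑prenyl)palladium reductively eliminates at the unsubstituted allyl terminus to give the linear prenyl group, and the neutral stannane leaves the ketone alone.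

**Step 4**
Reactants: 5 resorcinol
Product: 6 1,3‑bis(methoxymethoxy)benzene
Conditions: MOMCl (2.5 equiv), i‑Pr2NEt (3 equiv), CH2Cl2, 0 °C → rt
Reagents that add atoms: chloromethyl methyl ether (MOMCl), COCCl
Why: MOM protection by O‑alkylation installs the two directing groups needed for the metalations that follow.

**Step 5**
Reactants: 6 1,3‑bis(methoxymethoxy)benzene
Product: 8 1,3‑bis(methoxymethoxy)‑2‑(3‑methylbut‑2‑en‑1‑yl)benzene, via 2‑lithio‑1,3‑bis(methoxymethoxy)benzene 7 (not isolated)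
Conditions: n‑BuLi (1.1 equiv), THF, 0 °C → rt; CuI (10 mol %), prenyl bromide, −78 °C → rt
Reagents that add atoms: 3‑methylbut‑2‑en‑1‑yl bromide (prenyl bromide), CC(C)=CCBr; n‑butyllithium, CCCC[Li] (its lithium stays only in 7)
Why: Directed ortho‑metalation occurs at the position flanked by both OMOM groups, and copper‑catalysed SN2 allylation of the aryllithium with prenyl bromide gives the linear prenyl arene.

**Step 6**
Reactants: 8 1,3‑bis(methoxymethoxy)‑2‑(3‑methylbut‑2‑en‑1‑yl)benzene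
Product: 10 1‑bromo‑2,4‑bis(methoxymethoxy)‑3‑(3‑methylbut‑2‑en‑1‑yl)benzene, via C4‑aryllithium 9 (not isolated)
Conditions: n‑BuLi (1.2 equiv), TMEDA (1.2 equiv), THF, −20 → 0 °C; BrCH2CH2Br (1.5 equiv), −78 °C → rt
Reagents that add atoms: 1,2‑dibromoethane, BrCCBr; n‑butyllithium, CCCC[Li] (its lithium stays only in 9)
Why: A second directed ortho‑metalation next to OMOM (C4 and C6 are equivalent by symmetry) is kinetically faster than deprotonation of the hindered prenyl CH2, and the aryllithium is brominated by 1,2‑dibromoethane with loss of ethylene.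

**Step 7**
Reactants: 4 1‑[3,5‑bis(methoxymethoxy)‑2,6‑bis(3‑methylbut‑2‑en‑1‑yl)phenyl]ethan‑1‑one (1.2 equiv); 10 1‑bromo‑2,4‑bis(methoxymethoxy)‑3‑(3‑methylbut‑2‑en‑1‑yl)benzene
Product: 11 1‑[3,5‑bis(methoxymethoxy)‑2,6‑bis(3‑methylbut‑2‑en‑1‑yl)phenyl]‑2‑[2,4‑bis(methoxymethoxy)‑3‑(3‑methylbut‑2‑en‑1‑yl)phenyl]ethan‑1‑one
Conditions: Pd2(dba)3 (2.5 mol %), XPhos (6 mol %), NaOt‑Bu (2.2 equiv), toluene, 80 °C
Reagents that add atoms: none
Why: Palladium‑catalysed ketone α‑arylation (Buchwald–Hartwig–Miura type) joins the unhindered CH2 terminus of the methyl ketone enolate to the aryl bromide; the twisted di‑ortho‑substituted ketone cannot self‑condense, and the ortho‑OMOM group on the aryl partner stops a second arylation.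

**Step 8**
Reactants: 11 1‑[3,5‑bis(methoxymethoxy)‑2,6‑bis(3‑methylbut‑2‑en‑1‑yl)phenyl]‑2‑[2,4‑bis(methoxymethoxy)‑3‑(3‑methylbut‑2‑en‑1‑yl)phenyl]ethan‑1‑one
Product: 14 5‑[6‑hydroxy‑7‑(3‑methylbut‑2‑en‑1‑yl)‑1‑benzofuran‑2‑yl]‑4,6‑bis(3‑methylbut‑2‑en‑1‑yl)benzene‑1,3‑diol (target), via tetraphenol ketone 12 (not isolated), via cyclic hemiketal 13 (not isolated)
Conditions: 3 M aq HCl/MeOH (1:4), 45 °C, Ar, stop at full conversion
Reagents that add atoms: none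
Why: Acid‑catalysed acetal methanolysis frees the four phenols, the ring‑A 2‑hydroxyl adds 5‑exo‑trig to the ketone and the hemiketal dehydrates irreversibly to the aromatic furan (cyclodehydration of an o‑hydroxydeoxybenzoin); both events need much weaker acid than protonation of a prenyl alkene.

**Compound list**
1 | 3,5‑dihydroxyacetophenone | CC(=O)c1cc(O)cc(O)c1 | starting material
2 | 1‑[3,5‑bis(methoxymethoxy)phenyl]ethan‑1‑one | CC(=O)c1cc(OCOC)cc(OCOC)c1 | intermediate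
3 | 1‑[2,6‑dibromo‑3,5‑bis(methoxymethoxy)phenyl]ethan‑1‑one | CC(=O)c1c(Br)c(OCOC)cc(OCOC)c1Br | intermediate
4 | 1‑[3,5‑bis(methoxymethoxy)‑2,6‑bis(3‑methylbut‑2‑en‑1‑yl)phenyl]ethan‑1‑one | CC(=O)c1c(CC=C(C)C)c(OCOC)cc(OCOC)c1CC=C(C)C | intermediate
5 | resorcinol (benzene‑1,3‑diol) | Oc1cccc(O)c1 | starting material
6 | 1,3‑bis(methoxymethoxy)benzene | COCOc1cccc(OCOC)c1 | intermediate
7 | 2‑lithio‑1,3‑bis(methoxymethoxy)benzene | [Li]c1c(OCOC)cccc1OCOC | intermediate (not isolated)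
8 | 1,3‑bis(methoxymethoxy)‑2‑(3‑methylbut‑2‑en‑1‑yl)benzene | COCOc1cccc(OCOC)c1CC=C(C)C | intermediate
9 | [2,4‑bis(methoxymethoxy)‑3‑(3‑methylbut‑2‑en‑1‑yl)phenyl]lithium | [Li]c1ccc(OCOC)c(CC=C(C)C)c1OCOC | intermediate (not isolated)
10 | 1‑bromo‑2,4‑bis(methoxymethoxy)‑3‑(3‑methylbut‑2‑en‑1‑yl)benzene | COCOc1ccc(Br)c(OCOC)c1CC=C(C)C | intermediate
11 | 1‑[3,5‑bis(methoxymethoxy)‑2,6‑bis(3‑methylbut‑2‑en‑1‑yl)phenyl]‑2‑[2,4‑bis(methoxymethoxy)‑3‑(3‑methylbut‑2‑en‑1‑yl)phenyl]ethan‑1‑one | CC(C)=CCc1c(OCOC)ccc(CC(=O)c2c(CC=C(C)C)c(OCOC)cc(OCOC)c2CC=C(C)C)c1OCOC | intermediate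
12 | 1‑[3,5‑dihydroxy‑2,6‑bis(3‑methylbut‑2‑en‑1‑yl)phenyl]‑2‑[2,4‑dihydroxy‑3‑(3‑methylbut‑2‑en‑1‑yl)phenyl]ethan‑1‑one | CC(C)=CCc1c(O)ccc(CC(=O)c2c(CC=C(C)C)c(O)cc(O)c2CC=C(C)C)c1O | intermediate (not isolated)
13 | 2‑[3,5‑dihydroxy‑2,6‑bis(3‑methylbut‑2‑en‑1‑yl)phenyl]‑7‑(3‑methylbut‑2‑en‑1‑yl)‑2,3‑dihydro‑1‑benzofuran‑2,6‑diol (racemic, transient; its stereocentre is lost on dehydration) | OC1(Cc2ccc(O)c(CC=C(C)C)c2O1)c1c(CC=C(C)C)c(O)cc(O)c1CC=C(C)C | intermediate (not isolated)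
14 | 5‑[6‑hydroxy‑7‑(3‑methylbut‑2‑en‑1‑yl)‑1‑benzofuran‑2‑yl]‑4,6‑bis(3‑methylbut‑2‑en‑1‑yl)benzene‑1,3‑diol (achiral) | CC(C)=CCc1c(O)cc(O)c(CC=C(C)C)c1-c1cc2ccc(O)c(CC=C(C)C)c2o1 | target

**Totals**
Total steps: 8. Longest linear sequence: 5 (steps 1, 2, 3, 7, 8; the other branch, steps 4, 5, 6, 7, 8, is also 5).

**Three steps most likely to fail, with fallbacks**

Step 7 (α‑arylation between two congested partners; risk of slow coupling or hydrodebromination). The fallback sets out from 4 and 10 and comes back at 14, using the conventional alkyne logic held in reserve. Ketone 4 is treated with LDA and ClP(O)(OEt)2 to give the enol phosphate diethyl 1‑[3,5‑bis(methoxymethoxy)‑2,6‑bis(3‑methylbut‑2‑en‑1‑yl)phenyl]ethenyl phosphate F1. More LDA eliminates this in the same flask to the terminal alkyne 2‑ethynyl‑4,6‑bis(methoxymethoxy)‑1,3‑bis(3‑methylbut‑2‑en‑1‑yl)benzene F2. Copper‑free Sonogashira coupling of F2 with bromide 10 (PdCl2(MeCN)2, XPhos, Cs2CO3, MeCN, 80 °C) gives the diarylacetylene 1‑{[2,4‑bis(methoxymethoxy)‑3‑(3‑methylbut‑2‑en‑1‑yl)phenyl]ethynyl}‑3,5‑bis(methoxymethoxy)‑2,6‑bis(3‑methylbut‑2‑en‑1‑yl)benzene F3. Dilute HCl in MeOH removes the MOM groups to give 4‑{[3,5‑dihydroxy‑2,6‑bis(3‑methylbut‑2‑en‑1‑yl)phenyl]ethynyl}‑2‑(3‑methylbut‑2‑en‑1‑yl)benzene‑1,3‑diol F4, and Cs2CO3 in DMF at 60 °C closes this o‑alkynylphenol 5‑endo‑dig to 14.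

Step 8 (protic acid with three prenyl groups each ortho to a freed phenol; risk of 2,2‑dimethylchroman formation or alkene hydration). The fallback sets out from 11 and comes back at 12, avoiding any acid able to protonate an alkene. TESOTf and 2,2'‑bipyridyl in CH2Cl2 at 0 °C exchange the four aryl MOM ethers directly for silyl ethers, giving 1‑[3,5‑bis(triethylsilyloxy)‑2,6‑bis(3‑methylbut‑2‑en‑1‑yl)phenyl]‑2‑[2,4‑bis(triethylsilyloxy)‑3‑(3‑methylbut‑2‑en‑1‑yl)phenyl]ethan‑1‑one F5. TBAF buffered with AcOH (THF, 0 °C) then releases tetraphenol 12, this time isolated. PPTS with 4 Å sieves in CH2Cl2 at rt closes 12 through 13 to 14.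

Step 3 (double Stille at two di‑ortho‑substituted C–Br bonds; risk of incomplete second coupling or some branched 1,1‑dimethylallyl isomer). The fallback sets out from 1 and comes back at 4, replacing cross‑coupling with sigmatropic chemistry. Compound 1 is O‑alkylated twice with 3‑chloro‑3‑methylbut‑1‑yne (K2CO3, KI, cat. CuI, acetone) to 1‑[3,5‑bis(2‑methylbut‑3‑yn‑2‑yloxy)phenyl]ethan‑1‑one F6. Lindlar semi‑hydrogenation gives the bis(1,1‑dimethylallyl) ether 1‑[3,5‑bis(2‑methylbut‑3‑en‑2‑yloxy)phenyl]ethan‑1‑one F7. A double aromatic Claisen rearrangement (PhNEt2, 130 °C), steered by the meta‑acyl group to the positions flanking it, gives 1‑[3,5‑dihydroxy‑2,6‑bis(3‑methylbut‑2‑en‑1‑yl)phenyl]ethan‑1‑one F8. MOMCl/i‑Pr2NEt then converts F8 into 4.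

**Further compounds**
F1 | step 7 | diethyl 1‑[3,5‑bis(methoxymethoxy)‑2,6‑bis(3‑methylbut‑2‑en‑1‑yl)phenyl]ethenyl phosphate | C=C(OP(=O)(OCC)OCC)c1c(CC=C(C)C)c(OCOC)cc(OCOC)c1CC=C(C)C
F2 | step 7 | 2‑ethynyl‑4,6‑bis(methoxymethoxy)‑1,3‑bis(3‑methylbut‑2‑en‑1‑yl)benzene | C#Cc1c(CC=C(C)C)c(OCOC)cc(OCOC)c1CC=C(C)C
F3 | step 7 | 1‑{[2,4‑bis(methoxymethoxy)‑3‑(3‑methylbut‑2‑en‑1‑yl)phenyl]ethynyl}‑3,5‑bis(methoxymethoxy)‑2,6‑bis(3‑methylbut‑2‑en‑1‑yl)benzene | COCOc1ccc(C#Cc2c(CC=C(C)C)c(OCOC)cc(OCOC)c2CC=C(C)C)c(OCOC)c1CC=C(C)C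
F4 | step 7 | 4‑{[3,5‑dihydroxy‑2,6‑bis(3‑methylbut‑2‑en‑1‑yl)phenyl]ethynyl}‑2‑(3‑methylbut‑2‑en‑1‑yl)benzene‑1,3‑diol | CC(C)=CCc1c(O)ccc(C#Cc2c(CC=C(C)C)c(O)cc(O)c2CC=C(C)C)c1O
F5 | step 8 | 1‑[3,5‑bis(triethylsilyloxy)‑2,6‑bis(3‑methylbut‑2‑en‑1‑yl)phenyl]‑2‑[2,4‑bis(triethylsilyloxy)‑3‑(3‑methylbut‑2‑en‑1‑yl)phenyl]ethan‑1‑one | CC(C)=CCc1c(O[Si](CC)(CC)CC)ccc(CC(=O)c2c(CC=C(C)C)c(O[Si](CC)(CC)CC)cc(O[Si](CC)(CC)CC)c2CC=C(C)C)c1O[Si](CC)(CC)CC
F6 | step 3 | 1‑[3,5‑bis(2‑methylbut‑3‑yn‑2‑yloxy)phenyl]ethan‑1‑one | CC(=O)c1cc(OC(C)(C)C#C)cc(OC(C)(C)C#C)c1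
F7 | step 3 | 1‑[3,5‑bis(2‑methylbut‑3‑en‑2‑yloxy)phenyl]ethan‑1‑one | CC(=O)c1cc(OC(C)(C)C=C)cc(OC(C)(C)C=C)c1
F8 | step 3 | 1‑[3,5‑dihydroxy‑2,6‑bis(3‑methylbut‑2‑en‑1‑yl)phenyl]ethan‑1‑one | CC(=O)c1c(CC=C(C)C)c(O)cc(O)c1CC=C(C)C
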